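**Plan**

- Retrosynthesis: ring B (C1' CO2H, C2' and C4' OH, C5' aryl ether oxygen, C6' pentyl) is cut at C1'–C2' and C5'–C6'. Its 2',4'-dihydroxy pattern next to the carboxyl maps C2'–C5' onto a bis-silyloxy diene from a 4-aryloxyacetoacetate, and C1'–C6' onto an oct-2-ynoate.
- Further cuts: the ether O–CH2 bond of that acetoacetate (isocoumarin 8-OH plus methyl 4-chloroacetoacetate), then the isocoumarin O2–C1 and C3–C4 bonds (methyl orsellinate plus a hexanoyl unit).
- Forward: ring A is the arene of methyl orsellinate. The pyranone ring closes by enol lactonisation, the C4 side chain is attached by O-alkylation and turned into the diene, and ring B is built last by Diels–Alder reaction and aromatisation. Both benzyl groups are then removed.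
- Stereochemistry: the target has no stereocentre. Only regiochemistry must be controlled, by chelation for the free 8-OH and by diene/ynoate polarity for ring B.

Key step: step 10

Remark on the chemistry: primed numbers refer to ring B, unprimed numbers to the isocoumarin. Enol ether 11 and diene 12 are expected as mixtures of double-bond isomers and are drawn without alkene geometry. Cycloadduct 15 is a transient mixture of diastereomers.

**Route**

Step 1
Reactants: 1 methyl orsellinate (methyl 2,4-dihydroxy-6-methylbenzoate)
Product: 2 methyl 2,4-bis(benzyloxy)-6-methylbenzoate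
Conditions: BnBr (2.5 equiv), K2CO3, DMF, 60 °C
Reagents that add atoms: benzyl bromide, BrCc1ccccc1
Why: Williamson ether synthesis on both phenols, where the polar aprotic solvent and gentle heating should be enough to alkylate the hydrogen-bonded 2-OH as well as the free 4-OH.

Step 2
Reactants: 3 hexanoyl chloride
Product: 4 N-methoxy-N-methylhexanamide
Conditions: MeNHOMe·HCl, Et3N, CH2Cl2, 0 °C to rt
Reagents that add atoms: N,O-dimethylhydroxylamine hydrochloride, CNOC.Cl
Why: N-acylation of the amine by the acid chloride gives the Weinreb amide, which later acylates a carbanion only once through its chelated tetrahedral adduct.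

Step 3
Reactants: 2 methyl 2,4-bis(benzyloxy)-6-methylbenzoate; 4 N-methoxy-N-methylhexanamide
Product: 6 methyl 2,4-bis(benzyloxy)-6-(2-oxoheptyl)benzoate, via lithiated toluate 5 (not isolated)
Conditions: LiN(i-Pr)2 (1.1 equiv), THF, −78 °C; then 4, −78 °C; aq. NH4Cl
Reagents that add atoms: none
Why: Lateral lithiation of the ortho-toluate methyl group (vinylogously acidified by the ester) followed by Weinreb ketone synthesis, in which the adduct collapses to the ketone only on quench, so the product can neither protonate unreacted anion nor react twice.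

Step 4
Reactants: 6 methyl 2,4-bis(benzyloxy)-6-(2-oxoheptyl)benzoate
Product: 7 6,8-bis(benzyloxy)-3-pentyl-1H-isochromen-1-one
Conditions: p-TsOH·H2O (cat.), toluene, reflux, 4 Å molecular sieves
Reagents that add atoms: none
Why: Acid-catalysed enol lactonisation, in which the aryl-conjugated enol of the benzyl ketone attacks the ortho ester carbonyl (6-exo-trig) and methanol is expelled and trapped, under conditions that aryl benzyl ethers tolerate.

Step 5
Reactants: 7 6,8-bis(benzyloxy)-3-pentyl-1H-isochromen-1-one
Product: 8 6-(benzyloxy)-8-hydroxy-3-pentyl-1H-isochromen-1-one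
Conditions: BCl3 (1.1 equiv), CH2Cl2, −78 °C; then H2O
Reagents that add atoms: none
Why: Chelation-directed Lewis acid dealkylation, in which BCl3 bridges the lactone carbonyl and the peri 8-oxygen in a six-membered chelate so that chloride cleaves only that benzyl ether, while the unchelated 6-O-benzyl ether should survive one equivalent at low temperature.

Step 6
Reactants: 8 6-(benzyloxy)-8-hydroxy-3-pentyl-1H-isochromen-1-one; 9 methyl 4-chloroacetoacetate
Product: 10 methyl 4-{[6-(benzyloxy)-1-oxo-3-pentyl-1H-isochromen-8-yl]oxy}-3-oxobutanoate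
Conditions: NaH (2.2 equiv), NaI (cat.), THF–DMF, 0 °C to rt; then dilute aq. HCl
Reagents that add atoms: none
Why: Williamson O-alkylation of the sodium phenoxide at the chloromethyl carbon, as in the known preparation of 4-alkoxy- and 4-aryloxyacetoacetates, where the second equivalent of NaH holds the β-keto ester as its enolate and so shields the active methylene, and the non-nucleophilic base leaves the lactone alone.

Step 7
Reactants: 10 methyl 4-{[6-(benzyloxy)-1-oxo-3-pentyl-1H-isochromen-8-yl]oxy}-3-oxobutanoate
Product: 11 methyl 4-{[6-(benzyloxy)-1-oxo-3-pentyl-1H-isochromen-8-yl]oxy}-3-(trimethylsilyloxy)but-2-enoate (E/Z mixture)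
Conditions: Me3SiCl, Et3N, toluene, rt
Reagents that add atoms: chlorotrimethylsilane, C[Si](C)(C)Cl
Why: O-silylation of the readily enolised β-keto ester with chlorosilane and amine gives the β-silyloxy enoate, the standard first stage of a 1-alkoxy-1,3-bis(silyloxy)diene synthesis, and its alkene geometry is of no consequence.

Step 8
Reactants: 11 methyl 4-{[6-(benzyloxy)-1-oxo-3-pentyl-1H-isochromen-8-yl]oxy}-3-(trimethylsilyloxy)but-2-enoate
Product: 12 6-(benzyloxy)-8-{[4-methoxy-2,4-bis(trimethylsilyloxy)buta-1,3-dien-1-yl]oxy}-3-pentyl-1H-isochromen-1-one (geometric isomers)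
Conditions: LiN(i-Pr)2, Me3SiCl (internal quench), THF, −78 °C
Reagents that add atoms: chlorotrimethylsilane, C[Si](C)(C)Cl
Why: Kinetic γ-deprotonation at the OCH2 group (acidified by the enoate and by the aryloxy oxygen) gives a lithium dienolate that is O-silylated at once by the chlorosilane already present, before it can attack the lactone, which is the standard second stage of the bis-silyloxy diene synthesis.

Step 9
Reactants: 13 oct-2-ynoic acid
Product: 14 benzyl oct-2-ynoate
Conditions: BnBr, K2CO3, DMF, rt
Reagents that add atoms: benzyl bromide, BrCc1ccccc1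
Why: SN2 O-alkylation of the carboxylate by benzyl bromide under mild base, which avoids acyl activation and nucleophilic catalysts that could add to the ynoate.

Step 10
Reactants: 12 6-(benzyloxy)-8-{[4-methoxy-2,4-bis(trimethylsilyloxy)buta-1,3-dien-1-yl]oxy}-3-pentyl-1H-isochromen-1-one; 14 benzyl oct-2-ynoate
Product: 17 benzyl 5-{[6-(benzyloxy)-1-oxo-3-pentyl-1H-isochromen-8-yl]oxy}-2,4-dihydroxy-6-pentylbenzoate, via cyclohexa-1,4-diene cycloadduct 15 (not isolated), via bis(trimethylsilyl) ether 16 (not isolated)
Conditions: 14 (3 equiv), toluene, 120 °C, sealed tube; then 1 M HCl, THF, rt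
Reagents that add atoms: none
Why: This is a thermal normal-electron-demand (4+2) cycloaddition in which the aryloxy-bearing diene terminus C5', made the most nucleophilic carbon by the C4' silyloxy group and the C2' ketene acetal oxygens, bonds to the electrophilic β-carbon of the ynoate (C6') while the ketene acetal carbon C2' bonds to the ester-bearing α-carbon (C1'), giving cyclohexa-1,4-diene 15. The closest known reaction type is the Diels–Alder reaction and aromatisation of 1-alkoxy-1,3-bis(silyloxy)buta-1,3-dienes, including 4-alkoxy and 4-aryloxy members, with alk-2-ynoates to give 6-substituted 2,4-dihydroxybenzoates. Ring B is the only ring closed, by an intermolecular cycloaddition that makes both C–C bonds in one step, after which 1,4-elimination of methanol across C2' and C5' aromatises it to 16 and the acidic work-up removes the silyl groups. No stereocentre results, because the two sp3 centres of 15 are erased on aromatisation. The step needs regioselectivity (ester beside the C2' hydroxyl, pentyl beside the ether oxygen), which the matched polarity of diene and ynoate should secure, and it needs the aryloxy group to stay, which follows because C2' carries no hydrogen, so only methanol and not the phenol can leave in the aromatising elimination. The isocoumarin C3=C4 bond is an electron-rich enol ester alkene and should not compete as a dienophile.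

Step 11
Reactants: 17 benzyl 5-{[6-(benzyloxy)-1-oxo-3-pentyl-1H-isochromen-8-yl]oxy}-2,4-dihydroxy-6-pentylbenzoate
Product: 18 5-[(6-hydroxy-1-oxo-3-pentyl-1H-isochromen-8-yl)oxy]-2,4-dihydroxy-6-pentylbenzoic acid (target)
Conditions: H2 (1 atm), 10% Pd/C, EtOAc, rt
Reagents that add atoms: none
Why: Hydrogenolysis over Pd/C cleaves the benzyl ether and the benzyl ester under neutral conditions at room temperature, which spares the decarboxylation-prone 2,4-dihydroxybenzoic acid, while the trisubstituted enol lactone alkene is expected to be reduced far more slowly, so the reaction is stopped after uptake of two equivalents of hydrogen.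

**Compound list**

1 | methyl orsellinate (methyl 2,4-dihydroxy-6-methylbenzoate) | COC(=O)c1c(C)cc(O)cc1O | starting material
2 | methyl 2,4-bis(benzyloxy)-6-methylbenzoate | COC(=O)c1c(C)cc(OCc2ccccc2)cc1OCc1ccccc1 | intermediate
3 | hexanoyl chloride | CCCCCC(Cl)=O | starting material
4 | N-methoxy-N-methylhexanamide | CCCCCC(=O)N(C)OC | intermediate
5 | methyl 2,4-bis(benzyloxy)-6-(lithiomethyl)benzoate (lithiated toluate) | COC(=O)c1c(C[Li])cc(OCc2ccccc2)cc1OCc1ccccc1 | intermediate
6 | methyl 2,4-bis(benzyloxy)-6-(2-oxoheptyl)benzoate | COC(=O)c1c(CC(=O)CCCCC)cc(OCc2ccccc2)cc1OCc1ccccc1 | intermediate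
7 | 6,8-bis(benzyloxy)-3-pentyl-1H-isochromen-1-one | CCCCCc1cc2cc(OCc3ccccc3)cc(OCc3ccccc3)c2c(=O)o1 | intermediate
8 | 6-(benzyloxy)-8-hydroxy-3-pentyl-1H-isochromen-1-one | CCCCCc1cc2cc(OCc3ccccc3)cc(O)c2c(=O)o1 | intermediate
9 | methyl 4-chloroacetoacetate (methyl 4-chloro-3-oxobutanoate) | COC(=O)CC(=O)CCl | starting material
10 | methyl 4-{[6-(benzyloxy)-1-oxo-3-pentyl-1H-isochromen-8-yl]oxy}-3-oxobutanoate | CCCCCc1cc2cc(OCc3ccccc3)cc(OCC(=O)CC(=O)OC)c2c(=O)o1 | intermediate
11 | methyl 4-{[6-(benzyloxy)-1-oxo-3-pentyl-1H-isochromen-8-yl]oxy}-3-(trimethylsilyloxy)but-2-enoate (E/Z mixture, geometry not defined) | CCCCCc1cc2cc(OCc3ccccc3)cc(OCC(O[Si](C)(C)C)=CC(=O)OC)c2c(=O)o1 | intermediate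
12 | 6-(benzyloxy)-8-{[4-methoxy-2,4-bis(trimethylsilyloxy)buta-1,3-dien-1-yl]oxy}-3-pentyl-1H-isochromen-1-one (geometric isomers, geometry not defined) | CCCCCc1cc2cc(OCc3ccccc3)cc(OC=C(O[Si](C)(C)C)C=C(OC)O[Si](C)(C)C)c2c(=O)o1 | intermediate
13 | oct-2-ynoic acid | CCCCCC#CC(=O)O | starting material
14 | benzyl oct-2-ynoate | CCCCCC#CC(=O)OCc1ccccc1 | intermediate
15 | benzyl 3-{[6-(benzyloxy)-1-oxo-3-pentyl-1H-isochromen-8-yl]oxy}-6-methoxy-2-pentyl-4,6-bis(trimethylsilyloxy)cyclohexa-1,4-diene-1-carboxylate (mixture of diastereomers) | CCCCCC1=C(C(=O)OCc2ccccc2)C(OC)(O[Si](C)(C)C)C=C(O[Si](C)(C)C)C1Oc1cc(OCc2ccccc2)cc2cc(CCCCC)oc(=O)c12 | intermediate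
16 | benzyl 5-{[6-(benzyloxy)-1-oxo-3-pentyl-1H-isochromen-8-yl]oxy}-6-pentyl-2,4-bis(trimethylsilyloxy)benzoate | CCCCCc1c(C(=O)OCc2ccccc2)c(O[Si](C)(C)C)cc(O[Si](C)(C)C)c1Oc1cc(OCc2ccccc2)cc2cc(CCCCC)oc(=O)c12 | intermediate
17 | benzyl 5-{[6-(benzyloxy)-1-oxo-3-pentyl-1H-isochromen-8-yl]oxy}-2,4-dihydroxy-6-pentylbenzoate | CCCCCc1cc2cc(OCc3ccccc3)cc(Oc3c(O)cc(O)c(C(=O)OCc4ccccc4)c3CCCCC)c2c(=O)o1 | intermediate
18 | 5-[(6-hydroxy-1-oxo-3-pentyl-1H-isochromen-8-yl)oxy]-2,4-dihydroxy-6-pentylbenzoic acid | CCCCCc1cc2cc(O)cc(Oc3c(O)cc(O)c(C(=O)O)c3CCCCC)c2c(=O)o1 | target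

**Step count**

Total: 11 steps.
Longest linear sequence: 9 steps from methyl orsellinate (steps 1, 3, 4, 5, 6, 7, 8, 10, 11).

**Steps most likely to fail**

Step 10. The β-pentyl ynoate is a slow dienophile and the reacting diene terminus is hindered by the aryloxy group. Thermal desilylation of the diene back to the β-keto ester, or drift to a geometry that cannot reach the s-cis form, could therefore outrun cycloaddition. The fallback replaces the alkyne by its far more reactive allene isomer and keeps the same two ring bonds. It sets out from 3 and 12. Hexanoyl chloride 3 is converted to its ketene with Et3N in CH2Cl2 and trapped in a Wittig reaction with benzyl (triphenylphosphoranylidene)acetate to give benzyl octa-2,3-dienoate F1. Its conjugated 2,3-double bond should add to 12 in toluene between room temperature and 60 °C with the same orientation, giving benzyl 5-{[6-(benzyloxy)-1-oxo-3-pentyl-1H-isochromen-8-yl]oxy}-2-methoxy-6-pentylidene-2,4-bis(trimethylsilyloxy)cyclohex-3-ene-1-carboxylate F2. Loss of methanol across C1'–C2' and migration of the exocyclic double bond into the ring lead to 16, and the acidic work-up of step 10 returns the route at 17.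

Step 6. The hydrogen-bonded, peri-hindered 8-phenoxide is a weak nucleophile, so self-condensation of the chloroacetoacetate enolate could consume the electrophile before O-alkylation. The fallback sets out from 8 and uses a non-enolisable, masked 4-haloacetoacetate. Alkylation with methyl (E)-4-bromo-3-methoxybut-2-enoate and K2CO3 in acetone at reflux should give methyl (2E)-4-{[6-(benzyloxy)-1-oxo-3-pentyl-1H-isochromen-8-yl]oxy}-3-methoxybut-2-enoate F3. Hydrolysis of the methyl enol ether with aqueous HCl in THF then frees the ketone and returns the route at 10.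

Step 8. The lithium amide could instead deprotonate the allylic CH2 of the 3-pentyl group, the dienolate could attack the lactone, and the labile ketene acetal silyl group could be lost on isolation. The fallback sets out from 10, skips 11 and avoids any lithium base. Soft enolisation with Me3SiOTf (2.5 equiv) and Et3N in Et2O at 0 °C, a known way to doubly O-silylate 1,3-dicarbonyl compounds, should give the diene directly. The ammonium salt is filtered off under argon and the crude solution is carried into step 10, so the route is rejoined at 12. This fallback makes no compound outside the list (F0).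

**Further compounds**

F1 | step 10 | benzyl octa-2,3-dienoate (racemic) | CCCCC=C=CC(=O)OCc1ccccc1
F2 | step 10 | benzyl 5-{[6-(benzyloxy)-1-oxo-3-pentyl-1H-isochromen-8-yl]oxy}-2-methoxy-6-pentylidene-2,4-bis(trimethylsilyloxy)cyclohex-3-ene-1-carboxylate (mixture of stereoisomers) | CCCCC=C1C(C(=O)OCc2ccccc2)C(OC)(O[Si](C)(C)C)C=C(O[Si](C)(C)C)C1Oc1cc(OCc2ccccc2)cc2cc(CCCCC)oc(=O)c12
F0 | step 8 | none | none
F3 | step 6 | methyl (2E)-4-{[6-(benzyloxy)-1-oxo-3-pentyl-1H-isochromen-8-yl]oxy}-3-methoxybut-2-enoate | COC(=O)/C=C(/OC)COc1cc(OCc2ccccc2)cc2cc(CCCCC)oc(=O)c12
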